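A computer fit to falling substrate can carry the fall past what the charged reagent pays for, so I first ask what end state the reagent allows, then how fast it comes.

| flask | substrate | reagent | capture agent | temperature | remark | time |
|---|---|---|---|---|---|---|
| Saturday's | 2 M | 0.95 M | 0.10 M | 55 °C | run made earlier |  |
| Friday's | 2 M | 0.95 M | 0.10 M | 74 °C | run made earlier |  |
| ochre | 2.0 M | 1.90 M | 0.100 M | 70 °C |  | 25 h |
| teal | 2.0 M | 1.90 M | 0.100 M | 78 °C |  | 25 h |

1. which of these there is most of at the end, counted by the substrate in it, ochre (substrate / tris adduct / over-reaction product / double product / single product)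
2. which of these there is most of at the end, counted by the substrate in it, teal (substrate / tris adduct / over-reaction product / double product / single product)
3. how much there is at the end of the one of these that leads, in percent of the substrate charged: ochre
4. how much there is at the end of the one of these that leads, in percent of the substrate charged: teal



Neither table has a reagent column, so I read Friday's substrate for how the reagent goes.

| run | time / h | tris adduct / % | double product / % | over-reaction product / % | substrate / % | single product / % |
|---|---|---|---|---|---|---|
| Saturday's | 8.00 | 3 | 0 | 0 | 95 | 6 |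
| Saturday's | 15.0 | 1 | 4 | 3 | 93 | 6 |
| Saturday's | 25.0 | 2 | 0 | 2 | 89 | 11 |
| Saturday's | 30.0 | 0 | 1 | 0 | 87 | 10 |
| Friday's | 4.00 | 0 | 4 | 0 | 88 | 10 |
| Friday's | 8.00 | 0 | 1 | 3 | 81 | 17 |
| Friday's | 12.0 | 0 | 3 | 1 | 74 | 19 |
| Friday's | 15.0 | 0 | 3 | 0 | 76 | 21 |

(standard deviation of a reading: 1.5 percentage points)

Friday's first row gives a substrate loss of 0.0600 M h⁻¹. Its second and fourth rows give 0.0143 M h⁻¹, lower by a factor of 4.20. Yet the mean substrate falls from 94.0% to 78.5%. If the rate goes with [substrate][reagent], then late [reagent] is 0.285 of its early value.

So I define the reagent cost, the reagent spent per substrate lost, and, taking the early [reagent] as the charge, it reads 1.58, a rough reading under a scatter of 1.5 percentage points.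

Friday's last row, with 3% double product beside 21% single product, reads a second addition about as fast per molecule as the first, a ratio of 1.03 with the scatter on it.

At the reagent cost I read, I reckon that the reagent, the limiting reagent, pays for a substrate loss that leaves near 39.9% in ochre and in teal. With that ratio near one, single product then stands near 36.7%, so I expect substrate to lead, narrowly.

As for speed, Saturday's first row gives 0.0125 M h⁻¹. Scaling from it and Friday's puts ochre's start near 0.0863 M h⁻¹, so its reagent would last about 13.9 h at that pace, less than 25 h. Teal is hotter than ochre, so I expect ochre and teal both near their ends.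

The forecast gives substrate at 49% in ochre, “a close call favouring substrate”, and single product at 52% in teal.

Ochre ends with substrate at 60.3%, and teal with substrate at 55.0%, ahead of single product at 25.8%.

    substrate + reagent → single product + by-product (k = 6.36 × 10⁻⁴ M⁻¹ min⁻¹, Ea = 99.0 kJ mol⁻¹)
    reagent + single product → double product + by-product (k = 0.00104 M⁻¹ min⁻¹, Ea = 84.0 kJ mol⁻¹)
    reagent + double product → tris adduct + by-product (k = 0.00146 M⁻¹ min⁻¹, Ea = 81.0 kJ mol⁻¹)
    single product + capture agent → trapped intermediate (k = 8.00 × 10⁻⁴ M⁻¹ min⁻¹, Ea = 91.0 kJ mol⁻¹)
    2 reagent → homo dimer (k = 4.62 × 10⁻⁴ M⁻¹ min⁻¹, Ea = 71.0 kJ mol⁻¹)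
    double product → over-reaction product (k = 4.63 × 10⁻⁴ min⁻¹, Ea = 122 kJ mol⁻¹)
    (constants at 70 °C)

Teal has reagent down to 0.573% of its charge, beside by-product at 1.30 M and homo dimer at 0.296 M, so teal's cost is 2.10, against the 1.58 read from Friday's run. Teal's substrate step has half of its turnover up to 25 h behind it at 2.25 h, before that time, and ten times as long leaves teal's substrate at 54.7%. Teal's cost, applied to ochre's spent reagent with 5.4% left, puts ochre's substrate at 57.2%, and ochre holds 60.3%.

The readings were generated by integration for substances that don't exist.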